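The target is cut at C8: the chloro‑hydroxy‑cyclopentenone ring (C8–C12) is unfolded to a 3‑chloro‑5‑octadienylfuran that adds to a C1–C8 aldehyde and is closed again by a Piancatelli rearrangement. All chain stereochemistry rests on the contiguous, all‑syn C5/C6/C7 triacetoxy triad, which maps onto a C7 carbinol beside a cis C5=C6 alkene. One peracid epoxidation, steered by the C7 hydroxyl, makes both C–O bonds at C5 and C6 on the required face; acetate opening at C5 with inversion completes the triad. The epoxidation substrate is the (5Z,7S)‑7‑hydroxy‑8‑silyloxyoctenoate, made from (R)‑glyceraldehyde acetonide by a Z‑selective Wittig reaction.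

Key step: step 4

Remark: prostanoid numbering is used throughout (C1 ester carbon, C8 and C12 ring carbons carrying the chains, C9 ketone); the facial sense of the ring closure in step 17 is an assumption from analogy and is treated as the main risk.

**Chain fragment (C1–C8)**

Step 1
Reactants: 1 (4‑carboxybutyl)triphenylphosphonium bromide; 2 (R)‑2,3‑O‑isopropylideneglyceraldehyde
Product: 4 (5Z)‑6‑[(4S)‑2,2‑dimethyl‑1,3‑dioxolan‑4‑yl]hex‑5‑enoic acid, via phosphonium ylide 3 (not isolated)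
Conditions: NaN(SiMe3)2 (2.1 equiv), THF, 0 °C; then 2, −78 °C to rt; cold aq. HCl to pH 4
Reagents that add atoms: none
Why: Wittig reaction of a non‑stabilised, lithium‑free ylide should give the cis alkene under kinetic control, and the future C7 centre is carried over untouched from the aldehyde.

Step 2
Reactants: 4 (5Z)‑6‑[(4S)‑2,2‑dimethyl‑1,3‑dioxolan‑4‑yl]hex‑5‑enoic acid
Product: 5 methyl (5Z,7S)‑7,8‑dihydroxyoct‑5‑enoate
Conditions: HCl (cat.), MeOH, 0 °C to rt
Reagents that add atoms: methanol, CO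
Why: Fischer esterification and acid‑catalysed acetonide cleavage run in the same pot, and no bond to C7 is broken.

Step 3
Reactants: 5 methyl (5Z,7S)‑7,8‑dihydroxyoct‑5‑enoate
Product: 6 methyl (5Z,7S)‑8‑(tert‑butyldimethylsilyloxy)‑7‑hydroxyoct‑5‑enoate
Conditions: tert‑butyldimethylsilyl chloride (1.05 equiv), imidazole, CH2Cl2, −10 to 0 °C
Reagents that add atoms: tert‑butyldimethylsilyl chloride, CC(C)(C)[Si](C)(C)Cl
Why: Selective silylation of the primary hydroxyl of a 1,2‑diol leaves the C7 hydroxyl free as the directing group.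

Step 4
Reactants: 6 methyl (5Z,7S)‑8‑(tert‑butyldimethylsilyloxy)‑7‑hydroxyoct‑5‑enoate
Product: 7 methyl (5R,6S,7R)‑8‑(tert‑butyldimethylsilyloxy)‑5,6‑epoxy‑7‑hydroxyoctanoate (cis‑epoxide; threo to the 7‑hydroxyl)
Conditions: m‑chloroperbenzoic acid (1.3 equiv), solid NaHCO3, CH2Cl2, 0 °C
Reagents that add atoms: m‑chloroperbenzoic acid, OOC(=O)c1cccc(Cl)c1
Why: The peracid, bound by a hydrogen bond to the C7 hydroxyl, passes its terminal oxygen to C5=C6 through one concerted spiro (butterfly) transition state; this is the hydroxyl‑directed Prilezhaev epoxidation of a cis‑allylic alcohol, a reaction type known to be threo‑selective. The oxirane (O, C5, C6) closes in this single suprafacial [2+1] oxygen transfer with both C–O bonds forming together, so no separate exo or endo cyclisation is involved. The cis relation of C5 and C6 follows stereospecifically from the Z alkene. Their absolute sense (5R,6S) is set by C7: to avoid a clash with the C4 methylene across the cis double bond, C7 turns its hydrogen into the alkene plane, the hydroxyl and the silyloxymethyl group then flank opposite faces, and the hydroxyl‑bound peracid attacks from its own side. The step needs only diastereofacial selectivity (one alkene, inert ester), and the NaHCO3 buffer should keep the 5,6‑epoxy ester from acid‑induced opening or lactonisation.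

Step 5
Reactants: 7 methyl (5R,6S,7R)‑8‑(tert‑butyldimethylsilyloxy)‑5,6‑epoxy‑7‑hydroxyoctanoate
Product: 8 methyl (5S,6S,7R)‑5‑acetoxy‑8‑(tert‑butyldimethylsilyloxy)‑6,7‑dihydroxyoctanoate
Conditions: Ti(OiPr)4 (1.5 equiv), AcOH (5 equiv), CH2Cl2, rt; aq. tartaric acid work‑up
Reagents that add atoms: acetic acid, CC(=O)O
Why: Titanium‑templated opening of a 2,3‑epoxy alcohol by a carboxylic acid should occur at the carbon remote from the carbinol (C5) by SN2 attack with inversion, giving 5S; any acetate that drifts to O6 converges in step 6.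

Step 6
Reactants: 8 methyl (5S,6S,7R)‑5‑acetoxy‑8‑(tert‑butyldimethylsilyloxy)‑6,7‑dihydroxyoctanoate
Product: 9 methyl (5S,6R,7R)‑5,6,7‑triacetoxy‑8‑(tert‑butyldimethylsilyloxy)octanoate
Conditions: Ac2O, pyridine, 4‑(dimethylamino)pyridine (cat.), CH2Cl2, 0 °C to rt
Reagents that add atoms: acetic anhydride, CC(=O)OC(C)=O
Why: Standard acylation of two secondary hydroxyls with no change at any stereocentre (the descriptor at C6 changes only through priority).

Step 7
Reactants: 9 methyl (5S,6R,7R)‑5,6,7‑triacetoxy‑8‑(tert‑butyldimethylsilyloxy)octanoate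
Product: 10 methyl (5S,6R,7R)‑5,6,7‑triacetoxy‑8‑hydroxyoctanoate
Conditions: HF·pyridine, pyridine, THF, 0 °C to rt
Reagents that add atoms: none
Why: Acidic fluoride desilylation frees the primary alcohol without the base that would drive acetyl migration from O7 to O8.

Step 8
Reactants: 10 methyl (5S,6R,7R)‑5,6,7‑triacetoxy‑8‑hydroxyoctanoate
Product: 11 methyl (5S,6R,7S)‑5,6,7‑triacetoxy‑8‑oxooctanoate
Conditions: Dess–Martin periodinane, NaHCO3, CH2Cl2, 0 °C to rt; used crude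
Reagents that add atoms: none
Why: Buffered Dess–Martin oxidation gives the α‑acetoxy aldehyde under near‑neutral conditions that spare the C7 centre (its descriptor changes only through priority).

**Octadienyl bromide**

Step 9
Reactants: 12 1‑bromopent‑2‑yne; 13 prop‑2‑yn‑1‑ol
Product: 15 octa‑2,5‑diyn‑1‑ol, via copper acetylide 14 (not isolated)
Conditions: CuI (1 equiv), Cs2CO3 (1 equiv), DMF, rt
Reagents that add atoms: none
Why: Copper‑mediated coupling of a terminal alkyne with a propargylic bromide is the standard entry to skipped diynes.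

Step 10
Reactants: 15 octa‑2,5‑diyn‑1‑ol
Product: 16 (2Z,5Z)‑octa‑2,5‑dien‑1‑ol
Conditions: H2 (1 atm), Pd/CaCO3 poisoned with Pb(OAc)2, quinoline, EtOAc, rt
Reagents that add atoms: none
Why: Lindlar‑type semihydrogenation adds hydrogen syn to each alkyne and should stop at the Z,Z‑diene.

Step 11
Reactants: 16 (2Z,5Z)‑octa‑2,5‑dien‑1‑ol
Product: 17 (2Z,5Z)‑1‑bromoocta‑2,5‑diene
Conditions: CBr4, PPh3, CH2Cl2, −20 to 0 °C
Reagents that add atoms: carbon tetrabromide, BrC(Br)(Br)Br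
Why: Appel bromination of a primary allylic alcohol proceeds by SN2 displacement without touching the alkene geometry.

**Furan fragment**

Step 12
Reactants: 18 3‑bromofuran
Product: 20 (3‑bromofuran‑2‑yl)trimethylsilane, via 2‑lithio‑3‑bromofuran 19 (not isolated)
Conditions: LiN(iPr)2, THF, −78 °C; Me3SiCl
Reagents that add atoms: chlorotrimethylsilane, C[Si](C)(C)Cl
Why: Halogen‑directed deprotonation occurs at C2, between oxygen and bromine, and silylation blocks this position for the next two steps.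

Step 13
Reactants: 20 (3‑bromofuran‑2‑yl)trimethylsilane
Product: 22 (3‑chlorofuran‑2‑yl)trimethylsilane, via 3‑lithio‑2‑silylfuran 21 (not isolated)
Conditions: n‑BuLi, Et2O, −78 °C; C2Cl6, −78 °C to rt
Reagents that add atoms: hexachloroethane, ClC(Cl)(Cl)C(Cl)(Cl)Cl
Why: Bromine–lithium exchange followed by electrophilic chlorination swaps the halogen in place, and the silyl group keeps the anion from moving to C2.

Step 14
Reactants: 22 (3‑chlorofuran‑2‑yl)trimethylsilane; 17 (2Z,5Z)‑1‑bromoocta‑2,5‑diene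
Product: 24 {3‑chloro‑5‑[(2Z,5Z)‑octa‑2,5‑dien‑1‑yl]furan‑2‑yl}trimethylsilane, via 5‑lithiofuran 23 (not isolated)
Conditions: n‑BuLi, THF, −78 to −20 °C; then 17, −78 °C to rt
Reagents that add atoms: none
Why: With C2 blocked, lithiation takes the only remaining position next to oxygen, and the furyllithium alkylates the primary allylic bromide by direct SN2 attack with the Z alkenes intact.

Step 15
Reactants: 24 {3‑chloro‑5‑[(2Z,5Z)‑octa‑2,5‑dien‑1‑yl]furan‑2‑yl}trimethylsilane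
Product: 25 4‑chloro‑2‑[(2Z,5Z)‑octa‑2,5‑dien‑1‑yl]furan
Conditions: Bu4NF (wet), THF, 0 °C to rt
Reagents that add atoms: none
Why: Fluoride‑induced protodesilylation of a 2‑silylfuran, eased by the adjacent chlorine, frees the position that will carry C8.

**Fragment union and ring formation**

Step 16
Reactants: 25 4‑chloro‑2‑[(2Z,5Z)‑octa‑2,5‑dien‑1‑yl]furan (1.3 equiv); 11 methyl (5S,6R,7S)‑5,6,7‑triacetoxy‑8‑oxooctanoate
Product: 28 methyl (5S,6R,7R)‑5,6,7‑triacetoxy‑8‑{3‑chloro‑5‑[(2Z,5Z)‑octa‑2,5‑dien‑1‑yl]furan‑2‑yl}‑8‑hydroxyoctanoate (both C8 epimers), via 2‑lithiofuran 26 (not isolated), via furyltitanium triisopropoxide 27 (not isolated)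
Conditions: LiN(iPr)2, THF, −78 °C; ClTi(OiPr)3, −78 to −40 °C; then 11, −78 to −20 °C; aq. NH4Cl
Reagents that add atoms: none
Why: Kinetic deprotonation at the ring carbon between oxygen and chlorine, transmetalation to a weakly basic aryltitanium and aldehyde‑selective 1,2‑addition should spare the acetates and the ester; the C8 configuration is irrelevant because step 17 planarises C8.

Step 17
Reactants: 28 methyl (5S,6R,7R)‑5,6,7‑triacetoxy‑8‑{3‑chloro‑5‑[(2Z,5Z)‑octa‑2,5‑dien‑1‑yl]furan‑2‑yl}‑8‑hydroxyoctanoate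
Product: 31 methyl (5S,6R,7R)‑5,6,7‑triacetoxy‑7‑{(1S,5R)‑3‑chloro‑5‑hydroxy‑5‑[(2Z,5Z)‑octa‑2,5‑dien‑1‑yl]‑2‑oxocyclopent‑3‑en‑1‑yl}heptanoate, via ring‑opened dienol ketone 29 (not isolated), via C8 epimer 30 (not isolated)
Conditions: ZnCl2 (2 equiv), 1,4‑dioxane–H2O (4:1), pH 5–6, 70 °C, continued until 30 has equilibrated
Reagents that add atoms: water, O
Why: Piancatelli rearrangement: zinc‑assisted ionisation of the furylcarbinol, water attack at the alkyl‑bearing furan carbon (future C12), ring opening to the 1,4‑dihydroxypentadienyl cation 29 and conrotatory 4π electrocyclisation form the C8–C12 bond; closure on the C8 face opposite the C7 acetoxy group (side chain held by allylic 1,3‑strain against the C9 hydroxyl), with the new hydroxyl turned outward, should fix C12 as R and give C8 epimer 30, and C8, being α to the C9 ketone, should then equilibrate through the zinc enol to the more stable 8S arrangement with the two carbon chains trans.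

**Compound list**

1 | (4‑carboxybutyl)triphenylphosphonium bromide | OC(=O)CCCC[P+](c1ccccc1)(c1ccccc1)c1ccccc1.[Br-] | starting material
2 | (R)‑2,3‑O‑isopropylideneglyceraldehyde | CC1(C)OC[C@@H](O1)C=O | starting material
3 | sodium 5‑(triphenyl‑λ5‑phosphanylidene)pentanoate (ylide) | [Na+].[O-]C(=O)CCCC=P(c1ccccc1)(c1ccccc1)c1ccccc1 | intermediate (not isolated)
4 | (5Z)‑6‑[(4S)‑2,2‑dimethyl‑1,3‑dioxolan‑4‑yl]hex‑5‑enoic acid | CC1(C)OC[C@@H](O1)/C=C\CCCC(=O)O | intermediate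
5 | methyl (5Z,7S)‑7,8‑dihydroxyoct‑5‑enoate | OC[C@@H](O)/C=C\CCCC(=O)OC | intermediate
6 | methyl (5Z,7S)‑8‑(tert‑butyldimethylsilyloxy)‑7‑hydroxyoct‑5‑enoate | CC(C)(C)[Si](C)(C)OC[C@@H](O)/C=C\CCCC(=O)OC | intermediate (key‑step precursor)
7 | methyl (5R,6S,7R)‑8‑(tert‑butyldimethylsilyloxy)‑5,6‑epoxy‑7‑hydroxyoctanoate | CC(C)(C)[Si](C)(C)OC[C@@H](O)[C@@H]1O[C@@H]1CCCC(=O)OC | intermediate (key‑step product)
8 | methyl (5S,6S,7R)‑5‑acetoxy‑8‑(tert‑butyldimethylsilyloxy)‑6,7‑dihydroxyoctanoate | CC(C)(C)[Si](C)(C)OC[C@@H](O)[C@H](O)[C@@H](OC(C)=O)CCCC(=O)OC | intermediate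
9 | methyl (5S,6R,7R)‑5,6,7‑triacetoxy‑8‑(tert‑butyldimethylsilyloxy)octanoate | CC(C)(C)[Si](C)(C)OC[C@@H](OC(C)=O)[C@H](OC(C)=O)[C@@H](OC(C)=O)CCCC(=O)OC | intermediate
10 | methyl (5S,6R,7R)‑5,6,7‑triacetoxy‑8‑hydroxyoctanoate | OC[C@@H](OC(C)=O)[C@H](OC(C)=O)[C@@H](OC(C)=O)CCCC(=O)OC | intermediate
11 | methyl (5S,6R,7S)‑5,6,7‑triacetoxy‑8‑oxooctanoate | O=C[C@@H](OC(C)=O)[C@H](OC(C)=O)[C@@H](OC(C)=O)CCCC(=O)OC | intermediate
12 | 1‑bromopent‑2‑yne | CCC#CCBr | starting material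
13 | prop‑2‑yn‑1‑ol | C#CCO | starting material
14 | copper acetylide of prop‑2‑yn‑1‑ol (CuC≡CCH2OH) | OCC#C[Cu] | intermediate (not isolated)
15 | octa‑2,5‑diyn‑1‑ol | CCC#CCC#CCO | intermediate
16 | (2Z,5Z)‑octa‑2,5‑dien‑1‑ol | CC/C=C\C/C=C\CO | intermediate
17 | (2Z,5Z)‑1‑bromoocta‑2,5‑diene | CC/C=C\C/C=C\CBr | intermediate
18 | 3‑bromofuran | Brc1ccoc1 | starting material
19 | (3‑bromofuran‑2‑yl)lithium | [Li]c1occc1Br | intermediate (not isolated)
20 | (3‑bromofuran‑2‑yl)trimethylsilane | C[Si](C)(C)c1occc1Br | intermediate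
21 | [2‑(trimethylsilyl)furan‑3‑yl]lithium | C[Si](C)(C)c1occc1[Li] | intermediate (not isolated)
22 | (3‑chlorofuran‑2‑yl)trimethylsilane | C[Si](C)(C)c1occc1Cl | intermediate
23 | [4‑chloro‑5‑(trimethylsilyl)furan‑2‑yl]lithium | C[Si](C)(C)c1oc([Li])cc1Cl | intermediate (not isolated)
24 | {3‑chloro‑5‑[(2Z,5Z)‑octa‑2,5‑dien‑1‑yl]furan‑2‑yl}trimethylsilane | CC/C=C\C/C=C\Cc1cc(Cl)c(o1)[Si](C)(C)C | intermediate
25 | 4‑chloro‑2‑[(2Z,5Z)‑octa‑2,5‑dien‑1‑yl]furan | CC/C=C\C/C=C\Cc1cc(Cl)co1 | intermediate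
26 | {3‑chloro‑5‑[(2Z,5Z)‑octa‑2,5‑dien‑1‑yl]furan‑2‑yl}lithium | CC/C=C\C/C=C\Cc1cc(Cl)c([Li])o1 | intermediate (not isolated)
27 | {3‑chloro‑5‑[(2Z,5Z)‑octa‑2,5‑dien‑1‑yl]furan‑2‑yl}tris(propan‑2‑olato)titanium | CC/C=C\C/C=C\Cc1cc(Cl)c(o1)[Ti](OC(C)C)(OC(C)C)OC(C)C | intermediate (not isolated)
28 | methyl (5S,6R,7R)‑5,6,7‑triacetoxy‑8‑{3‑chloro‑5‑[(2Z,5Z)‑octa‑2,5‑dien‑1‑yl]furan‑2‑yl}‑8‑hydroxyoctanoate, both C8 epimers | CC/C=C\C/C=C\Cc1cc(Cl)c(o1)C(O)[C@@H](OC(C)=O)[C@H](OC(C)=O)[C@@H](OC(C)=O)CCCC(=O)OC | intermediate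
29 | ring‑opened intermediate drawn as its neutral dienol ketone: methyl (5S,6R,7R,14Z,17Z)‑5,6,7‑triacetoxy‑10‑chloro‑9‑hydroxy‑12‑oxoicosa‑8,10,14,17‑tetraenoate, C9 and C12 cis on C10=C11 | CC/C=C\C/C=C\CC(=O)/C=C(Cl)\C(O)=C[C@@H](OC(C)=O)[C@H](OC(C)=O)[C@@H](OC(C)=O)CCCC(=O)OC | intermediate (not isolated)
30 | (8R,12R) C8 epimer of the target: methyl (5S,6R,7R)‑5,6,7‑triacetoxy‑7‑{(1R,5R)‑3‑chloro‑5‑hydroxy‑5‑[(2Z,5Z)‑octa‑2,5‑dien‑1‑yl]‑2‑oxocyclopent‑3‑en‑1‑yl}heptanoate | CC/C=C\C/C=C\C[C@]1(O)C=C(Cl)C(=O)[C@@H]1[C@@H](OC(C)=O)[C@H](OC(C)=O)[C@@H](OC(C)=O)CCCC(=O)OC | intermediate (not isolated)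
31 | methyl (5S,6R,7R)‑5,6,7‑triacetoxy‑7‑{(1S,5R)‑3‑chloro‑5‑hydroxy‑5‑[(2Z,5Z)‑octa‑2,5‑dien‑1‑yl]‑2‑oxocyclopent‑3‑en‑1‑yl}heptanoate (8S,12R) | CC/C=C\C/C=C\C[C@]1(O)C=C(Cl)C(=O)[C@H]1[C@@H](OC(C)=O)[C@H](OC(C)=O)[C@H](CCCC(=O)OC)OC(C)=O | target

**Step count and risks**

Total steps: 17. Longest linear sequence: 10 steps (steps 1–8, 16, 17).

Most likely to fail, in order:

Step 17. Four processes threaten it:
- The helical sense of the conrotatory closure may be only weakly biased by C7, or biased the other way, so that the ring diastereomer with inverted C12 forms and must be separated.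
- Equilibration at C8 may stall.
- The furfuryl cation may be captured by the neighbouring C7 acetate, scrambling acyl groups between O7 and O8.
- Acetic acid may be lost across C7–C8 once the β‑acetoxy ketone exists.

The fallback acetylates C6 and C7 only after the ring is made, so that C7 carries a rigid, non‑participating dioxolane during the closure. It sets out from 8. Ketalisation (2,2‑dimethoxypropane, pyridinium p‑toluenesulfonate) gives methyl (5S,6R,7R)‑5‑acetoxy‑8‑(tert‑butyldimethylsilyloxy)‑6,7‑(isopropylidenedioxy)octanoate F1. Desilylation with HF·pyridine gives methyl (5S,6R,7R)‑5‑acetoxy‑8‑hydroxy‑6,7‑(isopropylidenedioxy)octanoate F2. Dess–Martin oxidation gives the sturdier α‑alkoxy aldehyde methyl (5S,6R,7S)‑5‑acetoxy‑6,7‑(isopropylidenedioxy)‑8‑oxooctanoate F3. Addition of 27 gives the furylcarbinol acetonide F4. The same ZnCl2 rearrangement gives the cyclopentenone acetonide F5. Aqueous acetic acid removes the ketal to give the 6,7‑diol F6. Acetylation with Ac2O in pyridine at 0 °C, which leaves the tertiary C12 hydroxyl alone, comes back to the route at 31.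

Step 16. The new C8 alkoxide may pull the acetyl group over from O7, the α‑acetoxy aldehyde may enolise and lose its C7 configuration, or the organometallic may attack an ester carbonyl. The fallback replaces the basic organometallic by a chromium‑mediated coupling. It sets out from 25: lithiation and iodine quench give 3‑chloro‑2‑iodo‑5‑[(2Z,5Z)‑octa‑2,5‑dien‑1‑yl]furan F7. F7 is joined to 11 by a Nozaki–Hiyama–Kishi reaction (CrCl2, NiCl2 cat., DMF, rt), a non‑basic carbonyl addition that tolerates esters, and comes back to the route at 28.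

Step 5. Acetate may attack C6 instead of C5, isopropoxide may exchange with the methyl ester, or the silyl group may migrate to O7. The fallback lets the ester itself open the epoxide. It sets out from 7: camphorsulfonic acid in wet CH2Cl2 should trigger 6‑exo attack of the ester carbonyl on C5 with inversion, giving the lactone (6S)‑6‑[(1S,2R)‑3‑(tert‑butyldimethylsilyloxy)‑1,2‑dihydroxypropyl]oxan‑2‑one F8. Methanolysis (Et3N, MeOH) opens it to methyl (5S,6R,7R)‑8‑(tert‑butyldimethylsilyloxy)‑5,6,7‑trihydroxyoctanoate F9. F9 is acetylated at once under the conditions of step 6 and comes back to the route at 9.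

Further compounds
F1 | step 17 | methyl (5S,6R,7R)‑5‑acetoxy‑8‑(tert‑butyldimethylsilyloxy)‑6,7‑(isopropylidenedioxy)octanoate | CC(C)(C)[Si](C)(C)OC[C@H]1OC(C)(C)O[C@@H]1[C@@H](OC(C)=O)CCCC(=O)OC
F2 | step 17 | methyl (5S,6R,7R)‑5‑acetoxy‑8‑hydroxy‑6,7‑(isopropylidenedioxy)octanoate | OC[C@H]1OC(C)(C)O[C@@H]1[C@@H](OC(C)=O)CCCC(=O)OC
F3 | step 17 | methyl (5S,6R,7S)‑5‑acetoxy‑6,7‑(isopropylidenedioxy)‑8‑oxooctanoate | O=C[C@H]1OC(C)(C)O[C@@H]1[C@@H](OC(C)=O)CCCC(=O)OC
F4 | step 17 | methyl (5S,6R,7R)‑5‑acetoxy‑8‑{3‑chloro‑5‑[(2Z,5Z)‑octa‑2,5‑dien‑1‑yl]furan‑2‑yl}‑8‑hydroxy‑6,7‑(isopropylidenedioxy)octanoate, both C8 epimers | CC/C=C\C/C=C\Cc1cc(Cl)c(o1)C(O)[C@H]1OC(C)(C)O[C@@H]1[C@@H](OC(C)=O)CCCC(=O)OC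
F5 | step 17 | methyl (5S,6R,7R)‑5‑acetoxy‑7‑{(1S,5R)‑3‑chloro‑5‑hydroxy‑5‑[(2Z,5Z)‑octa‑2,5‑dien‑1‑yl]‑2‑oxocyclopent‑3‑en‑1‑yl}‑6,7‑(isopropylidenedioxy)heptanoate | CC/C=C\C/C=C\C[C@]1(O)C=C(Cl)C(=O)[C@H]1[C@H]2OC(C)(C)O[C@@H]2[C@@H](OC(C)=O)CCCC(=O)OC
F6 | step 17 | methyl (5S,6S,7R)‑5‑acetoxy‑7‑{(1S,5R)‑3‑chloro‑5‑hydroxy‑5‑[(2Z,5Z)‑octa‑2,5‑dien‑1‑yl]‑2‑oxocyclopent‑3‑en‑1‑yl}‑6,7‑dihydroxyheptanoate | CC/C=C\C/C=C\C[C@]1(O)C=C(Cl)C(=O)[C@H]1[C@@H](O)[C@H](O)[C@@H](OC(C)=O)CCCC(=O)OC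
F7 | step 16 | 3‑chloro‑2‑iodo‑5‑[(2Z,5Z)‑octa‑2,5‑dien‑1‑yl]furan | CC/C=C\C/C=C\Cc1cc(Cl)c(I)o1
F8 | step 5 | (6S)‑6‑[(1S,2R)‑3‑(tert‑butyldimethylsilyloxy)‑1,2‑dihydroxypropyl]oxan‑2‑one | CC(C)(C)[Si](C)(C)OC[C@@H](O)[C@H](O)[C@@H]1CCCC(=O)O1
F9 | step 5 | methyl (5S,6R,7R)‑8‑(tert‑butyldimethylsilyloxy)‑5,6,7‑trihydroxyoctanoate | CC(C)(C)[Si](C)(C)OC[C@@H](O)[C@H](O)[C@@H](O)CCCC(=O)OC
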